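Assumption: acerosin is a planar, achiral flavone with no stereocentre, so "single enantiomer" means the compound itself and no step has to control configuration. 10 % F2 in N2 is taken as a purchasable reagent gas.

**Retrosynthetic overview**
1. Diosmin 1 (bulk citrus flavonoid) already holds rings A, C and B and every C–C bond of the target; hydrolysis of its rutinoside gives the aglycone diosmetin 2. No ring is built in the route.
2. Key disconnection: the two aryl C–O bonds C8–OMe and C6–OMe, made last and in one operation from the two A-ring C–H bonds of 2.
3. The electrophilic methoxy donor is methyl hypofluorite 5, made from fluorine 3 and methanol 4.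
4. The mono-methoxy compounds 6 and 7 both converge on acerosin 8.

**Route**

Step 1
Reactants: 1 diosmin (diosmetin 7-O-[α-L-rhamnopyranosyl-(1→6)-β-D-glucopyranoside])
Product: 2 diosmetin (5,7,3'-trihydroxy-4'-methoxyflavone)
Conditions: aq. H2SO4 (ca. 3 M) / ethylene glycol, 110 °C, 8 h; pour into water, filter, recrystallise
Reagents that add atoms: none
Why: Acid-catalysed glycoside (acetal) hydrolysis cleaves both O-glycosidic bonds at the anomeric carbons and releases the insoluble aglycone, while the aryl methyl ether and the flavone core are inert to hot aqueous acid; no stereocentre remains in the product.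

Step 2
Reactants: 3 fluorine (as 10 % F2 in N2), 4 methanol
Product: 5 methyl hypofluorite (kept as a cold, titrated EtCN–MeOH solution)
Conditions: 10 % F2/N2 bubbled into MeOH (ca. 1 M) in EtCN, −78 °C; N2 purge; iodometric titre; used at once
Reagents that add atoms: fluorine, FF; methanol, CO
Why: Direct O-fluorination of an alcohol with dilute elemental fluorine in a nitrile solvent is the established alkyl hypofluorite synthesis, and the product is stable enough below about −40 °C to be titrated and transferred cold.

Step 3
Reactants: 2 diosmetin, 5 methyl hypofluorite
Product: 8 acerosin, via 8-methoxydiosmetin 6 (not isolated), via 6-methoxydiosmetin 7 (not isolated)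
Conditions: 5 (2.1 equiv, added dropwise), CsF (6 equiv), MeOH–EtCN, −78 °C; aq. NaHSO3, then dil. HCl
Reagents that add atoms: methyl hypofluorite, COF
Why: Proposed new method: twofold electrophilic aromatic C–H methoxylation, in which the O–F bond of MeOF is polarised MeO(δ+)–F(δ−) so that C8 and C6 of the 7-phenolate of 2 (the sites NBS or I2 attack; the 7-OH, pKa about 7, is the only phenol the fluoride buffer ionises appreciably) displace fluoride at oxygen and each dienone re-aromatises by loss of HF to CsF, the remaining A-ring C–H position of 6 or 7 being expected to react ahead of the B ring, C3 or an ipso carbon; the closest known reaction types are the electrophilic α-methoxylation of enol acetates and silyl enol ethers with MeOF and the Elbs persulfate oxidation of 5-hydroxyflavones (a phenolate carbon attacking an electrophilic oxygen), neither of which, to my knowledge, has been used to methoxylate a phenolic arene C–H bond.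

**Compound list**
1 | diosmin (diosmetin 7-O-rutinoside) | COc1ccc(-c2cc(=O)c3c(O)cc(O[C@@H]4O[C@H](CO[C@@H]5O[C@@H](C)[C@H](O)[C@@H](O)[C@H]5O)[C@@H](O)[C@H](O)[C@H]4O)cc3o2)cc1O | starting material
2 | diosmetin (5,7,3'-trihydroxy-4'-methoxyflavone) | COc1ccc(-c2cc(=O)c3c(O)cc(O)cc3o2)cc1O | intermediate
3 | fluorine | FF | starting material
4 | methanol | CO | starting material
5 | methyl hypofluorite | COF | intermediate
6 | 8-methoxydiosmetin (5,7,3'-trihydroxy-8,4'-dimethoxyflavone) | COc1ccc(-c2cc(=O)c3c(O)cc(O)c(OC)c3o2)cc1O | intermediate
7 | 6-methoxydiosmetin (5,7,3'-trihydroxy-6,4'-dimethoxyflavone) | COc1ccc(-c2cc(=O)c3c(O)c(OC)c(O)cc3o2)cc1O | intermediate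
8 | acerosin (5,7,3'-trihydroxy-6,8,4'-trimethoxyflavone) | COc1ccc(-c2cc(=O)c3c(O)c(OC)c(O)c(OC)c3o2)cc1O | target

**Totals**
Total step count: 3.
Longest linear sequence: 2 steps (1 → 2 → 8); step 2 is a one-step reagent branch.

**Steps most likely to fail**

Step 3 (the proposed new C–H methoxylation) is the most likely to fail. The likely failure modes are:
- methoxylation of the B ring or of C3;
- ipso attack on 6, 7 or 8 to give quinone monoketals;
- fluoride-induced decomposition of 5 to formaldehyde and HF;
- poor solubility of 2 at −78 °C.

The fallback uses only known chemistry and sets out from 2. NBS (2.05 equiv) in DMF at 0 °C brominates the A ring selectively to give 6,8-dibromodiosmetin F1. Copper-mediated Ullmann-type methanolysis (NaOMe in excess, CuBr, MeOH–DMF, 110 °C, acidic work-up) then replaces both bromides by methoxide. This comes back to the route at 8; partial hydrodebromination is the known side reaction.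

Step 2 (generation of 5) is the second risk. It needs fluorine handling, the titre varies from batch to batch, and the reagent decomposes above about −40 °C. The fallback sets out from 4 and avoids elemental fluorine. Solid xenon difluoride in methanol gives methoxyxenon fluoride F2, which under BF3·OEt2 catalysis acts as an oxygen electrophile. It is used in place of 5 on neutral 2 in MeOH–CH2Cl2 at −40 °C, and the fallback comes back to the route at 8.

Step 1 (hydrolysis of 1) is the third risk. Diosmin is very poorly soluble, so hydrolysis can stop at the monoglycoside, and hot sulfuric acid can char or sulfonate the material. The fallback sets out from 1 and replaces acid by enzymes. Naringinase (α-L-rhamnosidase plus β-D-glucosidase activity) in acetate buffer pH 4.5 with 10 % DMSO at 50 °C first removes rhamnose to give diosmetin 7-O-β-D-glucopyranoside F3. The glucosidase then cleaves F3, and the fallback comes back to the route at 2.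

**Further compounds**
F1 | step 3 | 6,8-dibromodiosmetin (6,8-dibromo-5,7,3'-trihydroxy-4'-methoxyflavone) | COc1ccc(-c2cc(=O)c3c(O)c(Br)c(O)c(Br)c3o2)cc1O
F2 | step 2 | methoxyxenon fluoride | CO[Xe]F
F3 | step 1 | diosmetin 7-O-β-D-glucopyranoside | COc1ccc(-c2cc(=O)c3c(O)cc(O[C@@H]4O[C@H](CO)[C@@H](O)[C@H](O)[C@H]4O)cc3o2)cc1O
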